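In the first instants of cedar, X meets Q at full strength, and each X can go two ways: to Q or to another X.

| setting | alder | larch | cedar | birch |
|---|---|---|---|---|
| X | 0.10 M (fed, over 5.0 min) | 0.10 M (fed, over 5.0 min) | 0.10 M | 0.10 M |
| Q | 4.00 equiv | 4.00 equiv | 4.00 equiv | 4.00 equiv (in portions, 5, over 5.0 min) |
| time | 25 min | 25 min | 25 min | 25 min |
| remark | the addition at 60 °C, then warmed to 90 °C; the feed brings no volume worth counting | all else is in the flask from the start; the feed brings no volume worth counting | everything together at the start | first portion at the start, last at 5.0 min |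
| temperature |  | 90 °C | 90 °C | 90 °C |

    X + Q → X.Q (k1 = 0.13 L mol⁻¹ min⁻¹, Ea1 = 71.0 kJ mol⁻¹)
    X + 2 Q → J (k2 = 0.0087 L² mol⁻² min⁻¹, Ea2 = 64.0 kJ mol⁻¹)
    X.Q ⇌ D (K3 = 2.6, k3 = 0.059 min⁻¹, Ea3 = 119 kJ mol⁻¹, ΔH3 = −90.0 kJ mol⁻¹)
    Q → E (k4 = 3.8 × 10⁻⁵ min⁻¹, Ea4 = 129 kJ mol⁻¹)
    2 X → X2 (k5 = 0.20 L mol⁻¹ min⁻¹, Ea5 = 74.0 kJ mol⁻¹)
    (constants at 90 °C)

- percent here means X units held: one X2 counts as two
- for a step with 2 of a species take k times the square, and two of it per event
- the constants hold at 90 °C; other temperatures follow from the activation energies and enthalpies

- the flask with the highest amount of X2, in percent of the X charged ("all alike" if they lie within 1.5 percentage points) (alder / larch / cedar / birch / all alike)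
- final X2, as a percentage of the X charged, in alder
- final X2, as a percentage of the X charged, in larch
- final X2, as a percentage of the X charged, in cedar
- final X2, as a percentage of the X charged, in birch

I count lifetimes at the start of cedar. Capture by Q, through the steps to X.Q and J, is first order in X at the charged [Q] of 0.400 M. Dimerisation is counted by the X it removes, at the charged [X]:

capture: 0.0534 min⁻¹, lifetime 18.7 min
dimerisation: 0.0400 min⁻¹, lifetime 25.0 min

Capture is the faster, but not by much. I call the loss rate of X by dimerisation divided by its loss rate by capture, each per X at the concentrations of the moment, the split number, ρ. Here ρ = 0.749.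

In the middle of the run, [X] falls and ρ falls with it. Capture holds up, since the X charged is a quarter of the Q, so it stays nearly pseudo-first-order. The loss of Q to E hardly counts, as its half-life of 300 h is far longer than the 25 min run. The step between X.Q and D does not touch X.

Summing the falling split over the whole run gives the share of X that ends as X2:

share = 1 − ln(1 + ρ)/ρ = 25.4 % for cedar

This runs X to its end and holds Q at its charge, two errors of opposite sign, so I keep it.

Birch differs early. Counting the additions and not the Q used, its [Q] averages 0.200 M until the last portion, half the charge. For that stretch I hold the starting split, then apply the share to the X that remains: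

ρ early: 1.52; X left at 5.0 min: 71.8 %
X2 early: 17.0 %; ρ afterwards: 0.538
birch total: 31.4 %

So I put birch above cedar. Larch and alder bring X into play over the first 5.0 min, and I set both under cedar without a figure.

The forecast says birch, with 24.1 % in alder, 22.9 % in larch, 25.2 % in cedar and 29.6 % in birch. Its grounds are “I track X under two losses”, integrated piece by piece. For birch it differs from my 31.4 %.

The simulation gives birch, with 24.0 % in alder, 23.0 % in larch, 25.2 % in cedar and 29.8 % in birch.

The forecast stands on every count. At 5.00 min, birch holds 15.3 % of X2 and 73.8 % of X; with Q made up, ρ for that X is 0.553, which adds 15.1 % for a total of 30.4 %. A repeat of larch with 10.0 equiv of Q has ρ = 0.288, so the share is 12.1 %, and that flask holds 10.3 % of X2 at 25.0 min.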